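The readings were computed on assumed constants; the scatter is artificial.

The easy mistake in epsilon is to read 0.500 equiv of X as that much L. The east run warns against it.

| flask | Z | X | remark | time |
|---|---|---|---|---|
| east | 0.075 M | 4 equiv | run made earlier |  |
| delta | 0.050 M | 4.00 equiv |  | 1.0 h |
| gamma | 0.050 M | 1.20 equiv |  | 1.0 h |
| epsilon | 0.050 M | 0.500 equiv |  | 1.0 h |

- east (time / min: L / %, Z / %): 3.00: 54.9, 0; 5.00: 47.2, 0.3; 10.0: 34.3, 0; 20.0: 19.4, 0.4; 40.0: 5.7, 0

(readings scatter by 1 percentage point)

* which of these holds the largest part of the Z at the end of delta (J / E / Z / L)
* which of these holds the largest part of the Z at the end of gamma (J / E / Z / L)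
* which of these holds the largest part of the Z at the end of epsilon (J / E / Z / L)
* final L in epsilon, as a percentage of the Z charged

- no earlier run changes the charge of X; that part of a forecast is a guess

With X in excess, L in east falls pseudo-first-order, from 54.9% at 3.00 min to 5.7% at 40.0 min, so I read a rate constant of 0.0612 min⁻¹. Run back to the start, that line gives 66.0%. I call this the L share: the fraction of reacted Z that stands as L with the slow loss of L set aside, a reading that carries the scatter of east.

Two extreme versions of epsilon can be reckoned in the head, both with the X charged fully used. If the missing part of reacted Z took one X per Z, reacted Z equals the X charged, and L is 33.0%. If it took two, the same X reaches less Z, and L is 24.6%.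

Does the X get used? Z reads 0% at 3.00 min, so I allow it 5 half-lives there and take each as 0.600 min. Taking the step as first order in each partner, I estimate the half-life of X in epsilon at 7.20 min, far shorter than the 102 min that L would take to halve at the full X of epsilon. No earlier run changes X, so this scaling is a guess; I commit to L between 24.6% and 33.0%, and, with at least one X to each reacted Z, to Z at 50.0% or more, above L.

The forecast names E, L and Z as largest in delta, gamma and epsilon, and gives L in epsilon as 33%, within 22% to 48%, noting that “X is limiting”.

    E + X ⇌ G + J (K = 0.959, k = 0.493 L mol⁻¹ s⁻¹)
    L ⇌ D (K = 0.450, k = 0.0175 s⁻¹)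
    L + X → G + E (k = 0.00920 L mol⁻¹ s⁻¹)
    Z + X → G + L (k = 0.144 L mol⁻¹ s⁻¹)

Epsilon ends with L at 33.3%, beside the one-X extreme of 33.0%. Z left there is 50.8%, so 49.2% reacted against 0.500 equiv of X charged, with 0% of that X left, about one X per reacted Z. The neighbour of epsilon charged with 0.300 equiv of X then reckons as the L share times its charge, 19.8%, and it ends with L at 20.3%.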